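**Retrosynthetic overview**

1. Target ⇐ C1/C6 diol by oxidation and C2=C3 dehydrogenation; 15-OAc ⇐ 15-oxo-16-ene; ring D ⇐ 5-exo vinyl-radical closure (C13–C16) after aldol of the 7,20-lactone enolate (C8–C15) with 2-bromoacrolein.
2. 7,20-δ-Lactone ⇐ lactone switch: a temporary 6,20-γ-lactone (ring C5–C6–O–C20–C10, absent from the target) is opened by reduction and the C20 hydroxyl is relactonised onto C7.
3. Key disconnection C1–C10: ring A is closed by adding a C1 ketyl to C10 of a butenolide. The enabling feature is that C10 is β to the C6 carbonyl carbon and carries the C20–O carbon, with C6 and C20 cis on ring A. C6, C5, C10, C20 and O can therefore be tied up as a butenolide whose electrophilic β-carbon C10 lies four atoms from C1, and the cis-fused lactone fixes C5 relative to C10.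
4. Ring C ⇐ auxiliary-controlled Diels–Alder of butadiene with a C8=C9 acrylimide (sets C9, which then controls C10); C9–C10 ⇐ Heck coupling; butenolide with quaternary C4 ⇐ tetronic acid + prenol (Mitsunobu, Claisen, triflate); C1 ⇐ hydroformylation.
5. Order of ring formation: butenolide (temporary) → ring C → ring A (key) → 7,20-lactone → ring D.

Key step: step 8

Remark: atoms are numbered as in ent-kaurane (C1–C20); the C1 carbinol from step 8 is drawn as the expected epimer (either converges at step 19), and 2-bromoacrolein is taken as a commercial, stabilised reagent.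

**Route**

Step 1
Reactants: 1 tetronic acid; 2 prenol
Product: 3 4-(prenyloxy)furan-2(5H)-one
Conditions: PPh3, DIAD, THF, 0 °C to rt
Reagents that add atoms: none
Why: Mitsunobu O-alkylation of the acidic vinylogous acid should give the 4-O-prenyl tetronate needed for the rearrangement; no stereocentre is formed.

Step 2
Reactants: 3 4-(prenyloxy)furan-2(5H)-one
Product: 4 3-(2-methylbut-3-en-2-yl)tetronic acid
Conditions: PhMe, 130 °C (sealed tube), short reaction time, used crude
Reagents that add atoms: none
Why: Claisen rearrangement of the allyl vinyl ether should transfer the prenyl unit to the tetronate α-carbon with allylic inversion, forming the C4–C5 bond and the achiral gem-dimethyl quaternary carbon C4.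

Step 3
Reactants: 4 3-(2-methylbut-3-en-2-yl)tetronic acid
Product: 5 tetronate enol triflate
Conditions: Tf2O, i-Pr2NEt, CH2Cl2, −78 °C
Reagents that add atoms: triflic anhydride O=S(=O)(OS(=O)(=O)C(F)(F)F)C(F)(F)F
Why: O-sulfonylation of the enolic hydroxyl should give the vinyl triflate at the future C10 for cross-coupling; no stereocentre is formed.

Step 4
Reactants: 6 (R)-4-benzyloxazolidin-2-one; 7 acryloyl chloride
Product: 8 (R)-3-acryloyl-4-benzyloxazolidin-2-one
Conditions: n-BuLi, THF, −78 °C; then 7, −78 to 0 °C
Reagents that add atoms: none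
Why: N-acylation of the lithiated oxazolidinone attaches the chiral auxiliary to the C7–C8–C9 acrylate unit; its stereocentre comes from the commercial auxiliary.

Step 5
Reactants: 5 tetronate enol triflate; 8 (R)-3-acryloyl-4-benzyloxazolidin-2-one
Product: 9 (E)-butenolidyl acrylimide
Conditions: Pd(OAc)2 (5 mol %), P(o-tol)3, Et3N, DMF, 70 °C
Reagents that add atoms: none
Why: Mizoroki–Heck coupling of the enol triflate with the acrylimide should form the C9–C10 bond and, by syn β-hydride elimination, the E-configured C8=C9 dienophile.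

Step 6
Reactants: 9 (E)-butenolidyl acrylimide; 10 buta-1,3-diene
Product: 11 cyclohexene imide (trans Diels–Alder adduct)
Conditions: Et2AlCl (2.5 equiv), excess 10, CH2Cl2, −40 to −10 °C
Reagents that add atoms: none
Why: In this oxazolidinone-auxiliary-controlled Diels–Alder reaction the diene should add to the Et2AlCl-chelated s-cis imide on the face opposite the benzyl group, building ring C and setting C9 as in the target (C8–H trans, re-set in step 13).

Step 7
Reactants: 11 cyclohexene imide
Product: 12 aldehyde imide
Conditions: Rh(acac)(CO)2 (2 mol %), BiPhePhos, CO/H2 (1:1, 10 bar), PhMe, 60 °C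
Reagents that add atoms: carbon monoxide [C-]#[O+]
Why: Linear-selective rhodium-catalysed hydroformylation should convert only the terminal vinyl group on quaternary C4 into the C1 aldehyde, since the cyclohexene and the tetrasubstituted butenolide alkene are much less reactive; no stereocentre is formed.

Step 8
Reactants: 12 aldehyde imide
Product: 13 tricyclic hydroxy γ-lactone
Conditions: SmI2 (2.5 equiv), HMPA, t-BuOH (2 equiv), THF, −78 to 0 °C, slow addition of 12
Reagents that add atoms: none
Why: SmI2–HMPA should reduce the C1 aldehyde to a samarium ketyl that adds to C10, the β-carbon of the butenolide, giving the lactone α-radical at C5, which takes a second electron to the samarium enolate and is protonated by t-BuOH. The closest known reaction type is the SmI2-mediated aldehyde–α,β-unsaturated lactone reductive (ketyl–olefin) cyclisation with the tether on the α-carbon, which is also known for β,β-disubstituted acceptors that give quaternary carbons. Ring A (C1–C2–C3–C4–C5–C10) closes in the 6-endo-trig mode through a chair-like transition state helped by the C4 gem-dimethyl group. C10 is controlled by the C9 stereocentre: allylic 1,3-strain holds H9 in the butenolide plane beside the bulky C5 substituent, C8 with its acyl oxazolidinone shields one face, and the ketyl adds to the other (C11) face; C5 is set by protonation of the bicyclic enolate on its convex face to give the cis-fused γ-lactone (C6 and C20 cis), which base equilibration can also reach; the C1 carbinol, expected trans to C20, is of no consequence. The step needs attack at C10 rather than C5 (secured by the polarity of the butenolide and the stabilised α-lactone radical), cyclisation faster than reduction or pinacol coupling of the ketyl (secured by the gem-dimethyl effect and slow addition), and reduction of the aldehyde in preference to the imide and the isolated alkene (the aldehyde is the most easily reduced group).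

Step 9
Reactants: 13 tricyclic hydroxy γ-lactone
Product: 14 C1 TBS ether
Conditions: TBSOTf, 2,6-lutidine, CH2Cl2, 0 °C
Reagents that add atoms: tert-butyldimethylsilyl triflate CC(C)(C)[Si](C)(C)OS(=O)(=O)C(F)(F)F
Why: Silylation of the hindered secondary C1 hydroxyl should mask it so that it cannot compete with the C20 hydroxyl in the later lactonisation; no stereocentre changes.

Step 10
Reactants: 14 C1 TBS ether
Product: 15 triol
Conditions: LiBH4, MeOH (1 equiv), THF, 0 to 40 °C
Reagents that add atoms: none
Why: LiBH4 should reduce the γ-lactone to the C6/C20 diol (cleaving the temporary ring) and the acyl oxazolidinone to the C7 carbinol with release of the auxiliary; no stereocentre is touched.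

Step 11
Reactants: 15 triol
Product: 17 7,20-lactone alcohol, via δ-lactol 16 (not isolated)
Conditions: TEMPO (20 mol %), PhI(OAc)2 (2.2 equiv), CH2Cl2, rt
Reagents that add atoms: none
Why: In this TEMPO/PhI(OAc)2 oxidative lactonisation of a 1,5-diol the least hindered C7 carbinol should be oxidised first, its aldehyde trapped by the C20 hydroxyl as the six-membered lactol and oxidised on to the 7,20-lactone, leaving the doubly neopentyl C6 carbinol free; no stereocentre changes.

Step 12
Reactants: 17 7,20-lactone alcohol
Product: 18 bis-TBS 7,20-lactone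
Conditions: TBSCl, imidazole, DMF, rt
Reagents that add atoms: tert-butyldimethylsilyl chloride CC(C)(C)[Si](C)(C)Cl
Why: Silylation of the primary C6 hydroxyl protects it against the strong base of the next step; no stereocentre changes.

Step 13
Reactants: 18 bis-TBS 7,20-lactone; 19 2-bromoacrolein
Product: 20 aldol adduct (C15 epimers)
Conditions: LiN(i-Pr)2, THF, −78 °C; then 19, −78 °C
Reagents that add atoms: none
Why: Aldol addition of the lithium δ-lactone enolate to 2-bromoacrolein should occur on the enolate face syn to H9 (the usual cis-fusion preference of ring-fusion enolates), making C8 quaternary with C15 trans to C10; the C15 carbinol forms as a mixture that is converged in steps 15 and 16.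

Step 14
Reactants: 20 aldol adduct (C15 epimers)
Product: 21 tetracyclic allylic alcohol (C15 epimers)
Conditions: Bu3SnH, AIBN (cat.), PhH, 80 °C
Reagents that add atoms: none
Why: In this tin-hydride vinyl-radical cyclisation the C16 radical should close 5-exo-trig onto C13 of the cyclohexene from the axial C8 side chain, forming ring D with its exocyclic methylene and fixing C13 through the cis-1,3 bridge, while a moderate tin hydride concentration traps the C12 radical before homoallyl rearrangement.

Step 15
Reactants: 21 tetracyclic allylic alcohol (C15 epimers)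
Product: 22 15-oxo-16-ene
Conditions: Dess–Martin periodinane, NaHCO3, CH2Cl2, rt
Reagents that add atoms: none
Why: Dess–Martin oxidation of the allylic carbinol should converge both C15 epimers to the α-methylene ketone; no other stereocentre is affected.

Step 16
Reactants: 22 15-oxo-16-ene
Product: 23 15-alcohol
Conditions: NaBH4, CeCl3·7H2O, MeOH, −78 °C
Reagents that add atoms: none
Why: Luche 1,2-reduction should deliver hydride to C15 from the exo face of ring D (the face of C7 and H13, away from the C9–C11–C12 bridge), placing the hydroxyl syn to that bridge as in the target.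

Step 17
Reactants: 23 15-alcohol
Product: 24 15-acetate
Conditions: Ac2O, DMAP (cat.), pyridine, rt
Reagents that add atoms: acetic anhydride CC(=O)OC(C)=O
Why: DMAP-catalysed acylation of the only free hydroxyl installs the C15 acetate with retention.

Step 18
Reactants: 24 15-acetate
Product: 25 C1/C6 diol
Conditions: HF·pyridine, THF/pyridine, 0 °C to rt
Reagents that add atoms: none
Why: Fluoride-mediated desilylation should remove both TBS ethers while the acetate, lactone and exocyclic alkene survive; no stereocentre changes.

Step 19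
Reactants: 25 C1/C6 diol
Product: 26 keto aldehyde
Conditions: (COCl)2, DMSO, CH2Cl2, −78 °C; then Et3N, −78 to 0 °C
Reagents that add atoms: none
Why: Swern oxidation activates both hydroxyls before base is added, so the C1 ketone and C6 aldehyde should form together without lactol or lactone formation between them, and the cold, brief exposure to Et3N should leave C5 intact.

Step 20
Reactants: 26 keto aldehyde
Product: 27 target
Conditions: IBX, 4-methoxypyridine N-oxide, DMSO, rt to 40 °C
Reagents that add atoms: none
Why: IBX dehydrogenation of the ketone through its enol should give only the C2=C3 enone because C10 and C4 are quaternary, and the C6 aldehyde has no β-hydrogen and cannot be dehydrogenated.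

**Compound list**

1 | tetronic acid (4-hydroxyfuran-2(5H)-one) | O=C1C=C(O)CO1 | starting material
2 | prenol (3-methylbut-2-en-1-ol) | CC(C)=CCO | starting material
3 | 4-(3-methylbut-2-enyloxy)furan-2(5H)-one | CC(C)=CCOC1=CC(=O)OC1 | intermediate
4 | 4-hydroxy-3-(2-methylbut-3-en-2-yl)furan-2(5H)-one | C=CC(C)(C)C1=C(O)COC1=O | intermediate
5 | 4-(2-methylbut-3-en-2-yl)-5-oxo-2,5-dihydrofuran-3-yl trifluoromethanesulfonate | C=CC(C)(C)C1=C(OS(=O)(=O)C(F)(F)F)COC1=O | intermediate
6 | (R)-4-benzyloxazolidin-2-one | O=C1N[C@H](Cc2ccccc2)CO1 | starting material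
7 | acryloyl chloride | C=CC(Cl)=O | starting material
8 | (R)-3-acryloyl-4-benzyloxazolidin-2-one | C=CC(=O)N1[C@H](Cc2ccccc2)COC1=O | intermediate
9 | (R)-4-benzyl-3-[(E)-3-(4-(2-methylbut-3-en-2-yl)-5-oxo-2,5-dihydrofuran-3-yl)acryloyl]oxazolidin-2-one | C=CC(C)(C)C1=C(/C=C/C(=O)N2[C@H](Cc3ccccc3)COC2=O)COC1=O | intermediate
10 | buta-1,3-diene | C=CC=C | starting material
11 | cyclohex-3-ene (ring C) carrying trans the C8 acyl oxazolidinone and the C9 butenolide, C9 as in the target | C=CC(C)(C)C1=C(COC1=O)[C@@H]2CC=CC[C@H]2C(=O)N3[C@H](Cc4ccccc4)COC3=O | intermediate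
12 | aldehyde from 11 (C1 aldehyde on a CH2CH2 chain from C4) | O=CCCC(C)(C)C1=C(COC1=O)[C@@H]2CC=CC[C@H]2C(=O)N3[C@H](Cc4ccccc4)COC3=O | intermediate
13 | ring A closed: cis-fused 6,20-γ-lactone, quaternary C10 with C9 trans to C6, H5 cis to C9, C1–OH cis to C9 | O[C@@H]1CCC(C)(C)[C@H]2C(=O)OC[C@@]12[C@@H]3CC=CC[C@H]3C(=O)N4[C@H](Cc5ccccc5)COC4=O | intermediate
14 | C1 tert-butyldimethylsilyl ether of 13 | CC(C)(C)[Si](C)(C)O[C@@H]1CCC(C)(C)[C@H]2C(=O)OC[C@@]12[C@@H]3CC=CC[C@H]3C(=O)N4[C@H](Cc5ccccc5)COC4=O | intermediate
15 | triol (C6, C20 and C7 carbinols; C1 OTBS) | CC(C)(C)[Si](C)(C)O[C@@H]1CCC(C)(C)[C@@H](CO)[C@]1(CO)[C@@H]2CC=CC[C@H]2CO | intermediate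
16 | δ-lactol (C7 hemiacetal with O–C20, either C7 epimer) | CC(C)(C)[Si](C)(C)O[C@@H]1CCC(C)(C)[C@@H](CO)[C@@]12COC(O)[C@@H]3CC=CC[C@@H]23 | intermediate
17 | spiro 7,20-δ-lactone trans-fused to ring C, free C6 carbinol, C1 OTBS | CC(C)(C)[Si](C)(C)O[C@@H]1CCC(C)(C)[C@@H](CO)[C@@]12COC(=O)[C@@H]3CC=CC[C@@H]23 | intermediate
18 | C1,C6 bis-TBS ether of 17 | CC(C)(C)[Si](C)(C)O[C@@H]1CCC(C)(C)[C@@H](CO[Si](C)(C)C(C)(C)C)[C@@]12COC(=O)[C@@H]3CC=CC[C@@H]23 | intermediate
19 | 2-bromoacrolein (2-bromoprop-2-enal) | C=C(Br)C=O | starting material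
20 | aldol adduct: C8 quaternary as in the target (lactone now cis-fused to ring C), C15 carbinol as epimer mixture, C16 vinyl bromide | CC(C)(C)[Si](C)(C)O[C@@H]1CCC(C)(C)[C@@H](CO[Si](C)(C)C(C)(C)C)[C@@]12COC(=O)[C@@]3(C(O)C(Br)=C)CC=CC[C@@H]23 | intermediate
21 | ring D closed: 16-methylene bicyclo[3.2.1]octane, C13 as in the target, C15 carbinol as epimer mixture | C=C1[C@@H]2CC[C@@H]3[C@](C2)(C(=O)OC[C@]34[C@H](O[Si](C)(C)C(C)(C)C)CCC(C)(C)[C@H]4CO[Si](C)(C)C(C)(C)C)C1O | intermediate
22 | 15-oxo-16-ene | C=C1[C@@H]2CC[C@@H]3[C@](C2)(C(=O)OC[C@]34[C@H](O[Si](C)(C)C(C)(C)C)CCC(C)(C)[C@H]4CO[Si](C)(C)C(C)(C)C)C1=O | intermediate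
23 | 15-alcohol, hydroxyl syn to the C9–C11–C12 bridge (15R) | C=C1[C@@H]2CC[C@@H]3[C@](C2)(C(=O)OC[C@]34[C@H](O[Si](C)(C)C(C)(C)C)CCC(C)(C)[C@H]4CO[Si](C)(C)C(C)(C)C)[C@@H]1O | intermediate
24 | 15-acetate of 23 | C=C1[C@@H]2CC[C@@H]3[C@](C2)(C(=O)OC[C@]34[C@H](O[Si](C)(C)C(C)(C)C)CCC(C)(C)[C@H]4CO[Si](C)(C)C(C)(C)C)[C@@H]1OC(C)=O | intermediate
25 | C1/C6 diol | C=C1[C@@H]2CC[C@@H]3[C@](C2)(C(=O)OC[C@]34[C@H](O)CCC(C)(C)[C@H]4CO)[C@@H]1OC(C)=O | intermediate
26 | 1-oxo-6-al (2,3-dihydro target) | C=C1[C@@H]2CC[C@@H]3[C@](C2)(C(=O)OC[C@]34C(=O)CCC(C)(C)[C@H]4C=O)[C@@H]1OC(C)=O | intermediate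
27 | CNP0108627.4 | C=C1[C@@H]2CC[C@@H]3[C@](C2)(C(=O)OC[C@]32C(=O)C=CC(C)(C)[C@H]2C=O)[C@@H]1OC(C)=O | target

**Step count and risks**

Total step count: 20. Longest linear sequence: 19 (steps 1–3 and 5–20; step 4 is a one-step side branch).

Steps most likely to fail:

Step 8 (key step). The ketyl may be reduced further or dimerise by pinacol coupling before it reaches the fully substituted C10, and samarium chelation to the acyl oxazolidinone may erode the facial selectivity at C10. The fallback is an acyl-radical closure that sets out from 12 and comes back at 13. Pinnick oxidation (NaClO2, NaH2PO4, 2-methyl-2-butene) should give the carboxylic acid F1. PhSeSePh and PBu3 should convert it into the Se-phenyl selenoester F2. Bu3SnH and AIBN in benzene at 80 °C with slow addition should then effect the known 6-endo acyl-radical cyclisation onto the butenolide to give the ring A keto lactone F3, without any metal to chelate. Reduction of F3 with NaBH4 and CeCl3·7H2O at −40 °C, with hydride delivered anti to the C9 substituent, should return 13.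

Step 11. The neopentyl C20 or C6 carbinols may be oxidised in competition with the C7 carbinol, which would lead to isomeric lactones. The fallback sets out from 14 and comes back at 17. LiOH and H2O2 should cleave the auxiliary to give the carboxylic acid F4. i-Bu2AlH at −78 °C should reduce the γ-lactone (the aluminium carboxylate being inert) to the lactol F5, which is not isolated, and NaBH4 should reduce this to the dihydroxy acid F6. Acid-catalysed lactonisation (TsOH, benzene, 60 °C) should close the six-membered ring onto the C20 hydroxyl, rather than a seven-membered ring onto the C6 hydroxyl, to give 17.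

Step 13. The aldol adduct may revert by retro-aldol, the hindered ring-fusion enolate may form slowly, and the aldehyde may add to the wrong enolate face while the quaternary C8 is created next to the spiro centre. The fallback sets out from 18 and comes back at 22. Alkylation of the same lithium enolate with 2,3-dibromopropene should give the 2-bromoallyl lactone F7. Bu3SnH and AIBN should close ring D to the 15-deoxy methylene compound F8. Allylic oxidation with SeO2 and t-BuOOH should place a hydroxyl on the exo face of C15 to give the 15-epi alcohol F9, and Dess–Martin oxidation of F9 should give 22.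

**Further compounds**

F1 | step 8 | carboxylic acid from 12 (C1 acid) | OC(=O)CCC(C)(C)C1=C(COC1=O)[C@@H]2CC=CC[C@H]2C(=O)N3[C@H](Cc4ccccc4)COC3=O
F2 | step 8 | Se-phenyl selenoester of F1 | O=C([Se]c1ccccc1)CCC(C)(C)C2=C(COC2=O)[C@@H]3CC=CC[C@H]3C(=O)N4[C@H](Cc5ccccc5)COC4=O
F3 | step 8 | ring A keto lactone (1-oxo analogue of 13) | O=C1CCC(C)(C)[C@H]2C(=O)OC[C@@]12[C@@H]3CC=CC[C@H]3C(=O)N4[C@H](Cc5ccccc5)COC4=O
F4 | step 11 | C7 carboxylic acid from 14 | CC(C)(C)[Si](C)(C)O[C@@H]1CCC(C)(C)[C@H]2C(=O)OC[C@@]12[C@@H]3CC=CC[C@H]3C(O)=O
F5 | step 11 | C6 lactol acid (not isolated) | CC(C)(C)[Si](C)(C)O[C@@H]1CCC(C)(C)[C@H]2C(O)OC[C@@]12[C@@H]3CC=CC[C@H]3C(O)=O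
F6 | step 11 | C6,C20-dihydroxy C7 acid | CC(C)(C)[Si](C)(C)O[C@@H]1CCC(C)(C)[C@@H](CO)[C@]1(CO)[C@@H]2CC=CC[C@H]2C(O)=O
F7 | step 13 | C8 2-bromoallyl lactone | CC(C)(C)[Si](C)(C)O[C@@H]1CCC(C)(C)[C@@H](CO[Si](C)(C)C(C)(C)C)[C@@]12COC(=O)[C@@]3(CC(Br)=C)CC=CC[C@@H]23
F8 | step 13 | 15-deoxy 16-methylene tetracycle | C=C1[C@@H]2CC[C@@H]3[C@](C2)(C(=O)OC[C@]34[C@H](O[Si](C)(C)C(C)(C)C)CCC(C)(C)[C@H]4CO[Si](C)(C)C(C)(C)C)C1
F9 | step 13 | 15-epi alcohol (C15 epimer of 23) | C=C1[C@@H]2CC[C@@H]3[C@](C2)(C(=O)OC[C@]34[C@H](O[Si](C)(C)C(C)(C)C)CCC(C)(C)[C@H]4CO[Si](C)(C)C(C)(C)C)[C@H]1O
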